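The six-membered ring (C1 carbonyl, C2=C3, C4–OMe, C5, quaternary C6) bears at C6 the side chain C7H(Me)–C8(=O)Ar, which places the carbonyls C1 and C8 in a 1,4-relationship across C6–C7. Everything rests on cutting C1–C6. A chiral carbene turns a C1 aldehyde into an acyl-anion equivalent that adds to C6 of a tetrasubstituted aryl enone; this single operation closes the ring, creates the quaternary centre and, by syn proton delivery, the C7 centre. The precursor is the open-chain (Z)-enone aldehyde with allyl on C6, methyl on C7 and the C4 methoxy stereocentre, taken from (R)-epichlorohydrin; its geometry is fixed by carbocupration. Dehydrogenation at C2–C3 ends the route.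

Key step: step 9

Remark: atom labels C1–C8 follow the target throughout; C4 is R in every open-chain and saturated compound except 19 (S), and S in the target only because the C2=C3 bond changes the CIP ranking; the catalyst is the matched enantiomer of cis-2-(pentafluorophenyl)-5a,10b-dihydro-4H,6H-indeno[2,1-b][1,2,4]triazolo[4,3-d][1,4]oxazinium tetrafluoroborate (salt T), chosen by a trial with both antipodes.

Step 1
Reactants: 1 (R)-epichlorohydrin; 2 (1,3-dioxolan-2-ylmethyl)magnesium bromide
Product: 4 2-{2-[(2R)-oxiran-2-yl]ethyl}-1,3-dioxolane, via chlorohydrin 3 (not isolated)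
Conditions: CuI (10 mol %), THF, −30 → 0 °C; then aq. NaOH, rt
Reagents that add atoms: none
Why: Copper-catalysed Grignard opening of the epoxide at its unsubstituted carbon, followed by Williamson-type closure of the chlorohydrin, is the standard chain extension of epichlorohydrin and breaks no bond at the stereocentre, so the configuration of 1 becomes that of C4.

Step 2
Reactants: 4 2-{2-[(2R)-oxiran-2-yl]ethyl}-1,3-dioxolane; 5 lithium acetylide–ethylenediamine complex
Product: 6 (3R)-1-(1,3-dioxolan-2-yl)hex-5-yn-3-ol
Conditions: LiC≡CH·H2NCH2CH2NH2, DMSO, 0 °C → rt; aqueous work-up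
Reagents that add atoms: none
Why: SN2 opening of the terminal epoxide by the acetylide at its CH2 carbon (epoxide alkynylation) leaves the stereocentre untouched, and the dioxolane is inert to the basic medium.

Step 3
Reactants: 6 (3R)-1-(1,3-dioxolan-2-yl)hex-5-yn-3-ol
Product: 7 2-[(3R)-3-methoxyhex-5-yn-1-yl]-1,3-dioxolane
Conditions: NaH, MeI, THF, 0 °C → rt
Reagents that add atoms: iodomethane, CI
Why: Williamson etherification of the alkoxide should proceed without breaking the C–O bond at the stereocentre and without deprotonating the alkyne C–H under these conditions.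

Step 4
Reactants: 7 2-[(3R)-3-methoxyhex-5-yn-1-yl]-1,3-dioxolane
Product: 9 methyl (5R)-7-(1,3-dioxolan-2-yl)-5-methoxyhept-2-ynoate, via lithium acetylide 8 (not isolated)
Conditions: n-BuLi, THF, −78 °C; then ClCO2Me, −78 → 0 °C
Reagents that add atoms: methyl chloroformate, COC(=O)Cl
Why: Deprotonation of the terminal alkyne and C-acylation of the acetylide by the chloroformate (alkyne carboxylation) give the 2-ynoate without affecting the ether or the acetal.

Step 5
Reactants: 9 methyl (5R)-7-(1,3-dioxolan-2-yl)-5-methoxyhept-2-ynoate; 10 allylmagnesium bromide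
Product: 12 methyl (2Z,5R)-7-(1,3-dioxolan-2-yl)-5-methoxy-2-methyl-3-(prop-2-en-1-yl)hept-2-enoate, via alkenylcopper 11 (not isolated)
Conditions: CH2=CHCH2MgBr/CuBr·SMe2 (1:1), THF, −78 °C; then MeI, DMPU, −78 → −30 °C
Reagents that add atoms: iodomethane, CI
Why: Syn carbocupration of the 2-ynoate places allyl on C6 and copper on C7 on the same side, and the α-cuprio ester, which holds its configuration at low temperature (unlike the allenolate from a ynone), is C-methylated with retention (tandem conjugate addition–alkylation), so allyl and methyl end up cis, which is the Z geometry.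

Step 6
Reactants: 12 methyl (2Z,5R)-7-(1,3-dioxolan-2-yl)-5-methoxy-2-methyl-3-(prop-2-en-1-yl)hept-2-enoate
Product: 13 (2Z,5R)-7-(1,3-dioxolan-2-yl)-N,5-dimethoxy-N,2-dimethyl-3-(prop-2-en-1-yl)hept-2-enamide
Conditions: MeNH(OMe)·HCl, i-PrMgCl, THF, −20 → 0 °C
Reagents that add atoms: N,O-dimethylhydroxylamine hydrochloride, CNOC.Cl
Why: Acyl substitution of the methyl ester by the chloromagnesium amide (Weinreb amide formation) needs no base strong enough to deprotonate the γ positions, so the alkene geometry should be kept.

Step 7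
Reactants: 13 (2Z,5R)-7-(1,3-dioxolan-2-yl)-N,5-dimethoxy-N,2-dimethyl-3-(prop-2-en-1-yl)hept-2-enamide; 14 3,4-dimethoxyphenylmagnesium bromide
Product: 15 (2Z,5R)-1-(3,4-dimethoxyphenyl)-7-(1,3-dioxolan-2-yl)-5-methoxy-2-methyl-3-(prop-2-en-1-yl)hept-2-en-1-one
Conditions: THF, 0 °C → rt; aqueous work-up
Reagents that add atoms: none
Why: In this Weinreb ketone synthesis the aryl Grignard reagent should add only once, because the adduct stays chelated to magnesium until work-up, and conjugate addition is blocked by the fully substituted β-carbon.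

Step 8
Reactants: 15 (2Z,5R)-1-(3,4-dimethoxyphenyl)-7-(1,3-dioxolan-2-yl)-5-methoxy-2-methyl-3-(prop-2-en-1-yl)hept-2-en-1-one
Product: 16 (4R,6Z)-8-(3,4-dimethoxyphenyl)-4-methoxy-7-methyl-8-oxo-6-(prop-2-en-1-yl)oct-6-enal
Conditions: 1 M HCl, THF, rt
Reagents that add atoms: water, O
Why: Acid-catalysed acetal hydrolysis frees the C1 aldehyde under conditions too mild to move the tetrasubstituted double bond or to ionise the C4 ether.

Step 9
Reactants: 16 (4R,6Z)-8-(3,4-dimethoxyphenyl)-4-methoxy-7-methyl-8-oxo-6-(prop-2-en-1-yl)oct-6-enal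
Product: 17 (2S,4R)-2-[(2R)-1-(3,4-dimethoxyphenyl)-1-oxopropan-2-yl]-4-methoxy-2-(prop-2-en-1-yl)cyclohexan-1-one
Conditions: salt T (20 mol %), KN(SiMe3)2 (20 mol %), toluene, rt, HN(SiMe3)2 removed in vacuo; then 16, toluene, 23 → 60 °C, Ar
Reagents that add atoms: none
Why: Proposed new method: the carbene freed from salt T adds to the C1 aldehyde to give the enaminol, an acyl-anion equivalent, which attacks C6 of the enone and hands its hydroxyl proton to C7 on the same face before the catalyst is released; the closest known reaction type is the carbene-catalysed intramolecular Stetter reaction of aliphatic aldehydes onto β,β-disubstituted acceptors that forms quaternary centres, extended here to a fully substituted aryl enone. The ring closes in the 6-exo-trig mode through a chair-like transition state. C6 is controlled by that chair, in which the C4 methoxy group and the C6=C7 unit sit equatorial and the allyl group axial, with the matched catalyst enantiomer expected to shield the other face. C7 is controlled by the Z geometry of the enone, because syn delivery of C1 and H across C6=C7 ties the R configuration at C7 to the S configuration at C6, and the amine-free carbene leaves no external acid to protonate the enolate from the other side. The step needs addition at C6 in preference to aldehyde self-condensation, to closure of an aldehyde enolate onto C6 and to base-induced migration of the double bond; the substrate secures this through the polarisation of the enone toward C6 and the five-atom tether that makes the six-membered closure the only unstrained path for C1, supported by the absence of any free base.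

Step 10
Reactants: 17 (2S,4R)-2-[(2R)-1-(3,4-dimethoxyphenyl)-1-oxopropan-2-yl]-4-methoxy-2-(prop-2-en-1-yl)cyclohexan-1-one
Product: 20 (4S,6S)-6-[(2R)-1-(3,4-dimethoxyphenyl)-1-oxopropan-2-yl]-4-methoxy-6-(prop-2-en-1-yl)cyclohex-2-en-1-one, via lithium enolate 18 (not isolated), via sulfilimine adduct 19 (not isolated)
Conditions: LiN(i-Pr)2, THF, −78 °C; then PhS(Cl)=N-t-Bu, −78 °C
Reagents that add atoms: none
Why: In this Mukaiyama dehydrogenation the ring ketone can be deprotonated only at the C2 methylene (C6 is quaternary), which should be far faster than at the shielded C7 methine of the side-chain ketone; the enolate is sulfenylated at C2 and the adduct loses the sulfenamide by syn elimination at −78 °C, so the C2=C3 bond forms without touching a stereocentre.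

Compound list
1 | (R)-epichlorohydrin, (2R)-2-(chloromethyl)oxirane | ClC[C@H]1CO1 | starting material
2 | (1,3-dioxolan-2-ylmethyl)magnesium bromide | Br[Mg]CC1OCCO1 | starting material
3 | (2R)-1-chloro-4-(1,3-dioxolan-2-yl)butan-2-ol, present as its magnesium alkoxide | ClC[C@H](O)CCC1OCCO1 | intermediate (not isolated)
4 | 2-{2-[(2R)-oxiran-2-yl]ethyl}-1,3-dioxolane | C1COC(CC[C@@H]2CO2)O1 | intermediate
5 | lithium acetylide–ethylenediamine complex | [Li]C#C.NCCN | starting material
6 | (3R)-1-(1,3-dioxolan-2-yl)hex-5-yn-3-ol | C#CC[C@H](O)CCC1OCCO1 | intermediate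
7 | 2-[(3R)-3-methoxyhex-5-yn-1-yl]-1,3-dioxolane | C#CC[C@H](OC)CCC1OCCO1 | intermediate
8 | lithium acetylide of 7 | [Li]C#CC[C@H](OC)CCC1OCCO1 | intermediate (not isolated)
9 | methyl (5R)-7-(1,3-dioxolan-2-yl)-5-methoxyhept-2-ynoate | COC(=O)C#CC[C@H](OC)CCC1OCCO1 | intermediate
10 | allylmagnesium bromide | C=CC[Mg]Br | starting material
11 | methyl (5R)-2-cuprio-7-(1,3-dioxolan-2-yl)-5-methoxy-3-(prop-2-en-1-yl)hept-2-enoate, copper cis to allyl | C1(OCCO1)CC[C@@H](OC)C/C(CC=C)=C(/[Cu])C(=O)OC | intermediate (not isolated)
12 | methyl (2Z,5R)-7-(1,3-dioxolan-2-yl)-5-methoxy-2-methyl-3-(prop-2-en-1-yl)hept-2-enoate | C1(OCCO1)CC[C@@H](OC)C/C(CC=C)=C(/C)C(=O)OC | intermediate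
13 | (2Z,5R)-7-(1,3-dioxolan-2-yl)-N,5-dimethoxy-N,2-dimethyl-3-(prop-2-en-1-yl)hept-2-enamide | C1(OCCO1)CC[C@@H](OC)C/C(CC=C)=C(/C)C(=O)N(C)OC | intermediate
14 | 3,4-dimethoxyphenylmagnesium bromide | COc1ccc([Mg]Br)cc1OC | starting material
15 | (2Z,5R)-1-(3,4-dimethoxyphenyl)-7-(1,3-dioxolan-2-yl)-5-methoxy-2-methyl-3-(prop-2-en-1-yl)hept-2-en-1-one | C1(OCCO1)CC[C@@H](OC)C/C(CC=C)=C(/C)C(=O)c2ccc(OC)c(OC)c2 | intermediate
16 | (4R,6Z)-8-(3,4-dimethoxyphenyl)-4-methoxy-7-methyl-8-oxo-6-(prop-2-en-1-yl)oct-6-enal | O=CCC[C@@H](OC)C/C(CC=C)=C(/C)C(=O)c1ccc(OC)c(OC)c1 | intermediate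
17 | (2S,4R)-2-[(2R)-1-(3,4-dimethoxyphenyl)-1-oxopropan-2-yl]-4-methoxy-2-(prop-2-en-1-yl)cyclohexan-1-one | C=CC[C@@]1([C@@H](C)C(=O)c2ccc(OC)c(OC)c2)C[C@H](OC)CCC1=O | intermediate
18 | lithium enolate of 17 across C1–C2 | C=CC[C@@]1([C@@H](C)C(=O)c2ccc(OC)c(OC)c2)C[C@H](OC)CC=C1O[Li] | intermediate (not isolated)
19 | 17 carrying an N-tert-butyl-S-phenylsulfinimidoyl group at C2, configuration at C2 and at sulfur not defined | C=CC[C@@]1([C@@H](C)C(=O)c2ccc(OC)c(OC)c2)C[C@H](OC)CC(C1=O)S(=NC(C)(C)C)c3ccccc3 | intermediate (not isolated)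
20 | (4S,6S)-6-[(2R)-1-(3,4-dimethoxyphenyl)-1-oxopropan-2-yl]-4-methoxy-6-(prop-2-en-1-yl)cyclohex-2-en-1-one, CNP0199951.2 | C=CC[C@@]1([C@@H](C)C(=O)c2ccc(OC)c(OC)c2)C[C@H](OC)C=CC1=O | target

Total step count: 10. Longest linear sequence: 10 steps, from 1 to 20.

Steps most likely to fail

Step 9. The carbene-bound acyl-anion equivalent may add too slowly to the hindered, electron-rich and twisted enone. Aldehyde self-condensation, enolate closure onto C6 to a five-membered ring or migration of the C6=C7 double bond would then take over, and the facial selectivity at C6 may also be poor. The fallback is a 6-exo acyl radical cyclisation, which is known chemistry, and it sets out from 16. Pinnick oxidation (NaClO2, NaH2PO4, 2-methyl-2-butene, t-BuOH/H2O) should give (4R,6Z)-8-(3,4-dimethoxyphenyl)-4-methoxy-7-methyl-8-oxo-6-(prop-2-en-1-yl)oct-6-enoic acid F1. Treatment with (PhSe)2 and Bu3P in CH2Cl2 should convert it into Se-phenyl (4R,6Z)-8-(3,4-dimethoxyphenyl)-4-methoxy-7-methyl-8-oxo-6-(prop-2-en-1-yl)oct-6-eneselenoate F2. Slow addition of Bu3SnH with AIBN in benzene at 80 °C should release the nucleophilic acyl radical, which should close onto C6 through the same chair; the C7 radical then takes a hydrogen atom from the stannane, and the route is rejoined at 17. C7 would no longer be tied to the double-bond geometry, so an equilibration at C7 with DBU may be needed.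

Step 5. C-methylation of the α-cuprio ester may be slower than its isomerisation through the allenoate form, which would erode the Z geometry, or protonation may give the trisubstituted ester. The fallback sets out from 9. The same addition of CH2=CHCH2Cu is quenched at −78 °C with I2, which should trap 11 at once and with retention as methyl (2E,5R)-7-(1,3-dioxolan-2-yl)-2-iodo-5-methoxy-3-(prop-2-en-1-yl)hept-2-enoate F3. Negishi coupling with MeZnCl and Pd(PPh3)4 in THF should then replace iodine by methyl with retention and return to 12.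

Step 10. Before it is intercepted, the lithium enolate may exchange a proton with the C7 methine, epimerising the side-chain centre, or add across the ring to the aryl ketone. The fallback avoids a free enolate and sets out from 17. Soft enolisation with Me3SiOTf and Et3N in CH2Cl2 at 0 °C should silylate only the ring ketone, giving (2R)-1-(3,4-dimethoxyphenyl)-2-[(1S,5R)-5-methoxy-1-(prop-2-en-1-yl)-2-(trimethylsilyloxy)cyclohex-2-en-1-yl]propan-1-one F4. Saegusa–Ito oxidation with Pd(OAc)2 in MeCN at rt should then give 20.

Further compounds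
F1 | step 9 | (4R,6Z)-8-(3,4-dimethoxyphenyl)-4-methoxy-7-methyl-8-oxo-6-(prop-2-en-1-yl)oct-6-enoic acid | OC(=O)CC[C@@H](OC)C/C(CC=C)=C(/C)C(=O)c1ccc(OC)c(OC)c1
F2 | step 9 | Se-phenyl (4R,6Z)-8-(3,4-dimethoxyphenyl)-4-methoxy-7-methyl-8-oxo-6-(prop-2-en-1-yl)oct-6-eneselenoate | O=C([Se]c1ccccc1)CC[C@@H](OC)C/C(CC=C)=C(/C)C(=O)c2ccc(OC)c(OC)c2
F3 | step 5 | methyl (2E,5R)-7-(1,3-dioxolan-2-yl)-2-iodo-5-methoxy-3-(prop-2-en-1-yl)hept-2-enoate | C1(OCCO1)CC[C@@H](OC)C/C(CC=C)=C(/I)C(=O)OC
F4 | step 10 | (2R)-1-(3,4-dimethoxyphenyl)-2-[(1S,5R)-5-methoxy-1-(prop-2-en-1-yl)-2-(trimethylsilyloxy)cyclohex-2-en-1-yl]propan-1-one | C=CC[C@@]1([C@@H](C)C(=O)c2ccc(OC)c(OC)c2)C[C@H](OC)CC=C1O[Si](C)(C)C
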